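**Retrosynthetic overview**

1. Both tiglates are installed last on a diol. The ring oxirane comes from the enone by nucleophilic epoxidation guided by the free C4 hydroxyl (second and last ring formed).
2. The side-chain oxirane comes from a β-hydroxy α'-chloro ketone by syn-1,3 reduction and chloride displacement (first ring formed). The C8 hydroxyl is delivered to the allylic CH2 by selenium dioxide tethered to the C4 hydroxyl.
3. The C8–C9 bond (key bond) joins the isopropenyl group of an oxidised carvone to 1-bromo-3-chloro-3-methylbutan-2-one in a visible-light cobaloxime coupling that keeps the exocyclic methylene.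
4. The oxidised carvone comes from (R)-carvone by singlet-oxygen γ-hydroxylation, Mitsunobu inversion at C4 and α'-acetoxylation. The carbocycle and C5 are bought, and C5 relays to every other stereocentre.

Assumption: locants are those of carvone (C1 carbonyl, C2 methyl-bearing carbon, C5 side-chain carbon) and, in the side chain, C7 (alkene carbon on the ring), C14 (=CH2), C8 (carbinol), C9 (CH2), C10 (oxirane CH), C11 (CMe2); both enoates are (E) (tiglates), as the SMILES states.

**Route**

Step 1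
Reactants: 1 (R)-(−)-carvone
Product: 5 (4S,5R)-4-hydroxy-2-methyl-5-(prop-1-en-2-yl)cyclohex-2-en-1-one, via potassium dienolate 2 (not isolated), via silyl dienol ether 3 (not isolated), via silyl peroxide 4 (not isolated)
Conditions: KOtBu, THF, 0 °C; TMSCl; then O2, TPP (cat.), white LEDs, CH2Cl2, −78 °C; then PPh3, MeOH, −78 °C to rt
Reagents that add atoms: oxygen, O=O
Why: Thermodynamic γ-deprotonation and O-silylation give the linear dienol ether, which takes up sensitised singlet oxygen at C4 on the face opposite the neighbouring isopropenyl group (C4–O trans to C5) before phosphine reduction of the O–O bond, a dienol-ether photooxygenation (γ-hydroxylation of an enone).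

Step 2
Reactants: 5 (4S,5R)-4-hydroxy-2-methyl-5-(prop-1-en-2-yl)cyclohex-2-en-1-one
Product: 6 (4R,5R)-4-formyloxy-2-methyl-5-(prop-1-en-2-yl)cyclohex-2-en-1-one
Conditions: HCO2H, PPh3, DIAD, THF, 0 °C to rt
Reagents that add atoms: formic acid, OC=O
Why: Mitsunobu reaction in which the small, acidic formate displaces the oxyphosphonium group by SN2, inverting C4 so that its oxygen is now cis to the C5 substituent.

Step 3
Reactants: 6 (4R,5R)-4-formyloxy-2-methyl-5-(prop-1-en-2-yl)cyclohex-2-en-1-one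
Product: 7 (4R,5R,6S)-6-acetoxy-4-formyloxy-2-methyl-5-(prop-1-en-2-yl)cyclohex-2-en-1-one
Conditions: Mn(OAc)3·2H2O, benzene, reflux
Reagents that add atoms: manganese triacetate, CC(=O)[O-].CC(=O)[O-].CC(=O)[O-].[Mn+3]
Why: α'-Acetoxylation of an enone by trivalent manganese, whose C6 enolate takes acetate on the face opposite the C5 side chain to give the trans (diequatorial, also thermodynamically preferred) C5/C6 arrangement, as carvone itself does.

Step 4
Reactants: 7 (4R,5R,6S)-6-acetoxy-4-formyloxy-2-methyl-5-(prop-1-en-2-yl)cyclohex-2-en-1-one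
Product: 8 (4R,5R,6S)-6-acetoxy-4-hydroxy-2-methyl-5-(prop-1-en-2-yl)cyclohex-2-en-1-one
Conditions: KHCO3 (cat.), MeOH, 0 °C
Reagents that add atoms: none
Why: Base-catalysed transesterification removes the formate far faster than the acetate, freeing the C4 hydroxyl without touching a stereocentre.

Step 5
Reactants: 9 3-chloro-3-methylbutan-2-one
Product: 10 1-bromo-3-chloro-3-methylbutan-2-one
Conditions: Br2, MeOH, 0 °C to rt
Reagents that add atoms: bromine, BrBr
Why: Acid-catalysed α-bromination of a ketone, regiospecific because only the methyl side can enolise.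

Step 6
Reactants: 8 (4R,5R,6S)-6-acetoxy-4-hydroxy-2-methyl-5-(prop-1-en-2-yl)cyclohex-2-en-1-one; 10 1-bromo-3-chloro-3-methylbutan-2-one
Product: 11 (4R,5R,6S)-6-acetoxy-5-(6-chloro-6-methyl-5-oxohept-1-en-2-yl)-4-hydroxy-2-methylcyclohex-2-en-1-one
Conditions: Co(dmgH)2(py)Cl (10 mol%), 4CzIPN (2 mol%), Na2CO3, MeCN, 450 nm LEDs, rt
Reagents that add atoms: none
Why: Photochemical cobaloxime-mediated dehydrohalogenative (Heck-type) alkylation in which only the primary C–Br bond is activated, the electrophilic α-keto radical adds to the terminal carbon of the electron-rich isopropenyl group rather than to the enone, and divalent cobalt removes a hydrogen atom from the least hindered methyl group of the tertiary radical to restore an exocyclic methylene, so the C8–C9 bond forms without creating a stereocentre.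

Step 7
Reactants: 11 (4R,5R,6S)-6-acetoxy-5-(6-chloro-6-methyl-5-oxohept-1-en-2-yl)-4-hydroxy-2-methylcyclohex-2-en-1-one
Product: 15 (4R,5R,6S)-6-acetoxy-5-[(3S)-6-chloro-3-hydroxy-6-methyl-5-oxohept-1-en-2-yl]-4-hydroxy-2-methylcyclohex-2-en-1-one, via selenite monoester 12 (not isolated), via cyclic allylseleninate 13 (not isolated), via cyclic selenium diester 14 (not isolated)
Conditions: SeO2 (1.1 equiv), pyridine, 1,4-dioxane, 40 °C; then H2O
Reagents that add atoms: selenium dioxide, O=[Se]=O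
Why: Proposed new method: a hydroxyl-tethered Riley oxidation in which the axial C4 hydroxyl first binds tetravalent selenium as a selenite monoester, so that the ene reaction (Se to C14, H from C8) closes a six-membered seleninate on the C4 face with C9 turned away from the ring carbon C5 and the C5–H eclipsing the new alkene, and the suprafacial [2,3]-sigmatropic shift then puts oxygen on that same face of C8 to give, after hydrolysis of the divalent selenium diester, the (8S) alcohol; the closest known reaction is the intermolecular selenium dioxide allylic hydroxylation (ene reaction then [2,3] shift), which gives no facial control at such a carbon.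

Step 8
Reactants: 15 (4R,5R,6S)-6-acetoxy-5-[(3S)-6-chloro-3-hydroxy-6-methyl-5-oxohept-1-en-2-yl]-4-hydroxy-2-methylcyclohex-2-en-1-one
Product: 18 (4R,5R,6S)-6-acetoxy-5-{(3S)-4-[(2R)-3,3-dimethyloxiran-2-yl]-3-hydroxybut-1-en-2-yl}-4-hydroxy-2-methylcyclohex-2-en-1-one, via boron chelate 16 (not isolated), via chlorohydrin 17 (not isolated)
Conditions: Et2BOMe, THF/MeOH, −78 °C; NaBH4; AcOH, MeOH; then Cs2CO3, MeCN, 0 °C to rt
Reagents that add atoms: none
Why: Narasaka–Prasad reduction, in which external hydride attacks the six-membered boron chelate of the β-hydroxy ketone to give the syn-1,3-diol (C10 set by C8) faster than it attacks the enone, followed by 3-exo-tet displacement of the neighbouring tertiary chloride by the C10 alkoxide so that the oxirane keeps the C10 configuration.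

Step 9
Reactants: 18 (4R,5R,6S)-6-acetoxy-5-{(3S)-4-[(2R)-3,3-dimethyloxiran-2-yl]-3-hydroxybut-1-en-2-yl}-4-hydroxy-2-methylcyclohex-2-en-1-one
Product: 19 (2S,3S,4S,5R,6S)-6-acetoxy-5-{(3S)-4-[(2R)-3,3-dimethyloxiran-2-yl]-3-hydroxybut-1-en-2-yl}-2,3-epoxy-4-hydroxy-2-methylcyclohexan-1-one
Conditions: TBHP, DBU, CH2Cl2, 0 °C
Reagents that add atoms: tert-butyl hydroperoxide, CC(C)(C)OO
Why: Hydroxyl-directed Weitz–Scheffer (nucleophilic) epoxidation in which hydrogen bonding of the pseudo-axial C4 hydroxyl guides the hydroperoxide anion to C3 on the same face, so the oxirane forms cis to the C4 oxygen and to the side chain while the isolated alkene is left alone.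

Step 10
Reactants: 19 (2S,3S,4S,5R,6S)-6-acetoxy-5-{(3S)-4-[(2R)-3,3-dimethyloxiran-2-yl]-3-hydroxybut-1-en-2-yl}-2,3-epoxy-4-hydroxy-2-methylcyclohexan-1-one
Product: 20 (2S,3S,4S,5R,6S)-6-acetoxy-5-{(3S)-4-[(2R)-3,3-dimethyloxiran-2-yl]-3-[(E)-2-methylbut-2-enoyloxy]but-1-en-2-yl}-2,3-epoxy-2-methyl-4-[(E)-2-methylbut-2-enoyloxy]cyclohexan-1-one (CNP0407453.3)
Conditions: tiglic anhydride, DMAP, pyridine, CH2Cl2, 0 °C to rt
Reagents that add atoms: tiglic anhydride, C/C=C(\C)C(=O)OC(=O)/C(C)=C/C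
Why: DMAP-catalysed acylation of the two remaining secondary alcohols (C4 and C8) installs both (E)-2-methylbut-2-enoates without touching a stereocentre or the alkene geometry.

**Compound list**

1 | (R)-(−)-carvone, (5R)-2-methyl-5-(prop-1-en-2-yl)cyclohex-2-en-1-one | C=C(C)[C@@H]1CC=C(C)C(=O)C1 | starting material
2 | potassium (5S)-2-methyl-5-(prop-1-en-2-yl)cyclohexa-1,3-dien-1-olate (linear dienolate of 1) | C=C(C)[C@@H]1C=CC(C)=C([O-])C1.[K+] | intermediate
3 | trimethyl{[(5S)-2-methyl-5-(prop-1-en-2-yl)cyclohexa-1,3-dien-1-yl]oxy}silane | C=C(C)[C@@H]1C=CC(C)=C(O[Si](C)(C)C)C1 | intermediate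
4 | (4S,5R)-2-methyl-5-(prop-1-en-2-yl)-4-[(trimethylsilyl)peroxy]cyclohex-2-en-1-one | C=C(C)[C@@H]1[C@@H](OO[Si](C)(C)C)C=C(C)C(=O)C1 | intermediate
5 | (4S,5R)-4-hydroxy-2-methyl-5-(prop-1-en-2-yl)cyclohex-2-en-1-one (4-OH trans to isopropenyl) | C=C(C)[C@@H]1[C@@H](O)C=C(C)C(=O)C1 | intermediate
6 | (4R,5R)-4-formyloxy-2-methyl-5-(prop-1-en-2-yl)cyclohex-2-en-1-one (4-O cis to isopropenyl) | C=C(C)[C@@H]1[C@H](OC=O)C=C(C)C(=O)C1 | intermediate
7 | (4R,5R,6S)-6-acetoxy-4-formyloxy-2-methyl-5-(prop-1-en-2-yl)cyclohex-2-en-1-one | C=C(C)[C@@H]1[C@H](OC=O)C=C(C)C(=O)[C@H]1OC(C)=O | intermediate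
8 | (4R,5R,6S)-6-acetoxy-4-hydroxy-2-methyl-5-(prop-1-en-2-yl)cyclohex-2-en-1-one | C=C(C)[C@@H]1[C@H](O)C=C(C)C(=O)[C@H]1OC(C)=O | intermediate
9 | 3-chloro-3-methylbutan-2-one | CC(=O)C(C)(C)Cl | starting material
10 | 1-bromo-3-chloro-3-methylbutan-2-one | BrCC(=O)C(C)(C)Cl | intermediate
11 | (4R,5R,6S)-6-acetoxy-5-(6-chloro-6-methyl-5-oxohept-1-en-2-yl)-4-hydroxy-2-methylcyclohex-2-en-1-one | C=C(CCC(=O)C(C)(C)Cl)[C@@H]1[C@H](O)C=C(C)C(=O)[C@H]1OC(C)=O | intermediate
12 | hydrogen selenite (O–Se(=O)–OH) monoester of the C4 hydroxyl of 11, other centres as in 11 | C=C(CCC(=O)C(C)(C)Cl)[C@@H]1[C@H](O[Se](=O)O)C=C(C)C(=O)[C@H]1OC(C)=O | intermediate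
13 | cyclic seleninate: Se(=O) bridging O4 and C14 in a six-membered ring, (Z)-C7=C8 alkene with C9 cis to C14, ring centres as in 11 | O=[Se]1C/C(=C\CC(=O)C(C)(C)Cl)[C@@H]2[C@H](O1)C=C(C)C(=O)[C@H]2OC(C)=O | intermediate
14 | cyclic selenium diester: seven-membered O4–Se–O8 ring, C8 (S), exocyclic C7=C14 restored, ring centres as in 11 | C=C1[C@@H]2[C@H](O[Se]O[C@H]1CC(=O)C(C)(C)Cl)C=C(C)C(=O)[C@H]2OC(C)=O | intermediate
15 | (4R,5R,6S)-6-acetoxy-5-[(3S)-6-chloro-3-hydroxy-6-methyl-5-oxohept-1-en-2-yl]-4-hydroxy-2-methylcyclohex-2-en-1-one | C=C([C@@H]1[C@H](O)C=C(C)C(=O)[C@H]1OC(C)=O)[C@H](CC(=O)C(C)(C)Cl)O | intermediate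
16 | diethylboron chelate of 15 (six-membered O8–BEt2–O=C10 ring, centres as in 15) | C=C([C@@H]1[C@H](O)C=C(C)C(=O)[C@H]1OC(C)=O)[C@@H]1CC(C(C)(C)Cl)=[O+][B-](CC)(CC)O1 | intermediate
17 | (4R,5R,6S)-6-acetoxy-5-[(3S,5R)-6-chloro-3,5-dihydroxy-6-methylhept-1-en-2-yl]-4-hydroxy-2-methylcyclohex-2-en-1-one | C=C([C@@H]1[C@H](O)C=C(C)C(=O)[C@H]1OC(C)=O)[C@H](C[C@@H](O)C(C)(C)Cl)O | intermediate
18 | (4R,5R,6S)-6-acetoxy-5-{(3S)-4-[(2R)-3,3-dimethyloxiran-2-yl]-3-hydroxybut-1-en-2-yl}-4-hydroxy-2-methylcyclohex-2-en-1-one | C=C([C@@H]1[C@H](O)C=C(C)C(=O)[C@H]1OC(C)=O)[C@H](C[C@H]1OC1(C)C)O | intermediate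
19 | (2S,3S,4S,5R,6S)-6-acetoxy-5-{(3S)-4-[(2R)-3,3-dimethyloxiran-2-yl]-3-hydroxybut-1-en-2-yl}-2,3-epoxy-4-hydroxy-2-methylcyclohexan-1-one | C=C([C@@H]1[C@H](O)[C@@H]2O[C@]2(C)C(=O)[C@H]1OC(C)=O)[C@H](C[C@H]1OC1(C)C)O | intermediate
20 | (2S,3S,4S,5R,6S)-6-acetoxy-5-{(3S)-4-[(2R)-3,3-dimethyloxiran-2-yl]-3-[(E)-2-methylbut-2-enoyloxy]but-1-en-2-yl}-2,3-epoxy-2-methyl-4-[(E)-2-methylbut-2-enoyloxy]cyclohexan-1-one | C=C([C@@H]1[C@H](OC(=O)/C(C)=C/C)[C@@H]2O[C@]2(C)C(=O)[C@H]1OC(C)=O)[C@H](C[C@H]1OC1(C)C)OC(=O)/C(C)=C/C | target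

**Step count**

Total steps: 10. Longest linear sequence: 9 (steps 1–4 and 6–10 from carvone; step 5 prepares the coupling partner).

**Steps most likely to fail, with fallbacks**

Step 6 (photochemical cobaloxime coupling). The risks are alkene regioisomers from hydrogen removal at C8 or C5, a second alkylation of the product alkene, and low conversion. The fallback sets out from 7 and from 9 and returns at 11. Catalytic SeO2 with TBHP in CH2Cl2 oxidises the isopropenyl methyl of 7 to allylic alcohol F1. Ketone 9 is converted with HC(OMe)3 and catalytic TsOH into dimethyl ketal F2. Heating F1 with F2 and catalytic propionic acid in toluene at 110 °C gives allyl vinyl ether F3, which rearranges in the same pot by a [3,3] Claisen (Saucy–Marbet) shift to formate F4; this fixes the exocyclic methylene regiospecifically. Methanolysis of the formate as in step 4 then gives 11.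

Step 7 (the proposed tethered selenium dioxide hydroxylation). The risks are a C8 epimer mixture if the untethered pathway competes, over-oxidation of C8 or of the C4 alcohol, and α-oxidation of the side-chain ketone at C9. The fallback uses known chemistry, sets out from 8 and from 9, and returns at 15. Catalytic SeO2 with TBHP, followed by MnO2 if the allylic alcohol persists, converts the isopropenyl methyl of 8 into enal F5, which equilibrates with its cis-fused lactol. Ketone 9 is converted with TMSOTf and Et3N into silyl enol ether F6. A Mukaiyama aldol addition of F6 to F5 promoted by MgBr2·OEt2, with aqueous work-up, gives 15 directly. In this variant C8 is controlled only by chelation between the C4 hydroxyl and the aldehyde, so the 8-epimer would have to be removed by chromatography.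

Step 9 (hydroxyl-directed nucleophilic epoxidation). The risks are loss or migration of the base-labile C6 acetate and epoxidation on the wrong face. The fallback sets out from 18 and returns at 20. Acylation first with tiglic anhydride and DMAP gives bis-tiglate enone F7. Luche reduction (NaBH4, CeCl3·7H2O, MeOH, −78 °C) gives allylic alcohol F8 with the C1 hydroxyl cis to the C5 side chain, as carvone gives cis-carveol. VO(acac)2 with TBHP then epoxidises the ring alkene syn to that hydroxyl to give epoxy alcohol F9; the side-chain alkene has no free hydroxyl next to it and is left alone. Dess–Martin oxidation of F9 gives 20.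

**Further compounds**

F1 | step 6 | (4R,5R,6S)-6-acetoxy-4-formyloxy-5-(3-hydroxyprop-1-en-2-yl)-2-methylcyclohex-2-en-1-one | C=C(CO)[C@@H]1[C@H](OC=O)C=C(C)C(=O)[C@H]1OC(C)=O
F2 | step 6 | 3-chloro-2,2-dimethoxy-3-methylbutane | COC(C)(OC)C(C)(C)Cl
F3 | step 6 | (4R,5R,6S)-6-acetoxy-5-{3-[(3-chloro-3-methylbut-1-en-2-yl)oxy]prop-1-en-2-yl}-4-formyloxy-2-methylcyclohex-2-en-1-one | C=C(COC(=C)C(C)(C)Cl)[C@@H]1[C@H](OC=O)C=C(C)C(=O)[C@H]1OC(C)=O
F4 | step 6 | (4R,5R,6S)-6-acetoxy-5-(6-chloro-6-methyl-5-oxohept-1-en-2-yl)-4-formyloxy-2-methylcyclohex-2-en-1-one | C=C(CCC(=O)C(C)(C)Cl)[C@@H]1[C@H](OC=O)C=C(C)C(=O)[C@H]1OC(C)=O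
F5 | step 7 | 2-[(1R,2R,6S)-6-acetoxy-2-hydroxy-4-methyl-5-oxocyclohex-3-en-1-yl]prop-2-enal (ring centres as in 8) | C=C(C=O)[C@@H]1[C@H](O)C=C(C)C(=O)[C@H]1OC(C)=O
F6 | step 7 | [(3-chloro-3-methylbut-1-en-2-yl)oxy]trimethylsilane | C=C(O[Si](C)(C)C)C(C)(C)Cl
F7 | step 9 | 4,8-bis-O-tiglate of 18 (enone, all centres as in 18) | C=C([C@@H]1[C@H](OC(=O)/C(C)=C/C)C=C(C)C(=O)[C@H]1OC(C)=O)[C@H](C[C@H]1OC1(C)C)OC(=O)/C(C)=C/C
F8 | step 9 | C1 allylic alcohol of F7 (1-OH cis to the C5 side chain, other centres as in F7) | C=C([C@@H]1[C@H](OC(=O)/C(C)=C/C)C=C(C)[C@H](O)[C@H]1OC(C)=O)[C@H](C[C@H]1OC1(C)C)OC(=O)/C(C)=C/C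
F9 | step 9 | 2,3-epoxy C1 alcohol (oxirane cis to 1-OH and to the C5 side chain, other centres as in 20) | C=C([C@@H]1[C@H](OC(=O)/C(C)=C/C)[C@@H]2O[C@]2(C)[C@H](O)[C@H]1OC(C)=O)[C@H](C[C@H]1OC1(C)C)OC(=O)/C(C)=C/C
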